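The constants to be had from larch and cedar are the equilibrium ratio K = cZ/cE at 85 °C and at 118 °C, and the heat that links the two. What I want from them is the amount of Z at the end of four flasks:

| flask | E | L | G | temperature | remark | time |
|---|---|---|---|---|---|---|
| larch | 0.10 M | 0.030 M | 0.25 mol% | 85 °C | run made earlier |  |
| cedar | 0.10 M | 0.030 M | 1 mol% | 118 °C | run made earlier |  |
| Wednesday's | 0.10 M | 0.0300 M | 0.5 mol% | 110 °C |  | 5.0 h |
| Friday's | 0.10 M | 0.0300 M | 0.5 mol% | 70 °C |  | 5.0 h |
| Sunday's | 0.10 M | 0.0300 M | 0.5 mol% | 90 °C |  | 5.0 h |
| Thursday's | 0.10 M | 0.0300 M | 0.5 mol% | 130 °C |  | 5.0 h |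

| run | time / h | Z / % | E / % |
|---|---|---|---|
| larch | 3.00 | 52.9 | 17.5 |
| larch | 6.00 | 52.5 | 18.4 |
| larch | 15.0 | 51.3 | 16.4 |
| larch | 20.0 | 51.6 | 17.9 |
| cedar | 0.500 | 34.2 | 35.4 |
| cedar | 1.00 | 33.2 | 36.9 |
| cedar | 2.50 | 33.2 | 36.8 |
| cedar | 6.00 | 33.2 | 36.8 |

(standard deviation of a reading: 1 percentage point)

- the numbers in the tables scatter with a standard deviation of 1 percentage point
- reactions considered so far: E + G <-> G + Z; E + L -> J

- which flask leads in amount of Z, in percent of the E charged ("all alike" within 1.5 percentage points) (Wednesday's / Friday's / Sunday's / Thursday's / all alike)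
- how much Z is there at the end, in percent of the E charged: Wednesday's
- how much Z is there at the end, in percent of the E charged: Friday's
- how much Z is there at the end, in percent of the E charged: Sunday's
- how much Z is there at the end, in percent of the E charged: Thursday's

I take the settings one at a time. Time: by hand, a longer run adds nothing once both steps are over, and the readings of larch stay flat from 3.00 h to 20.0 h. The loading of G: a catalyst speeds both directions of E to Z alike, so it sets how soon and not where, and the four flasks share 0.5 mol% anyway. Larch stood flat by its first reading with less G than these flasks, but Friday's is colder than either run, so there the end state is an assumption.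

The charge of L: each L takes one E into J, so L is the limiting reagent and E and Z share a pool of 70.0% of the E charged. The readings agree within their scatter, since at the last reading of each run Z and E add up to 69.5% in larch and 70.0% in cedar.

Temperature: I read K as 2.97 in larch and 0.901 in cedar, so the step from E to Z releases about 42.1 kJ mol⁻¹.

I reckon with what stays behind. The left fraction is the part of the pool still E at equilibrium, one divided by one plus K. For Thursday's, at 130 °C, I put K at 0.613, so the left fraction is 62.0% and Z is the rest of the pool, 26.6%. In the same way I get 37.9% for Wednesday's, 49.7% for Sunday's and 59.2% for Friday's, which leads.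

The forecast names Friday's, with 59% there, 49.6% for Sunday's, 37.9% for Wednesday's and 26.6% for Thursday's, in its words: “Cooler flasks therefore favour Z.”

Friday's leads with 59.9%, then Sunday's with 50.1%, Wednesday's with 38.2% and Thursday's with 26.6%.

    E + G ⇌ G + Z (K = 1.20, k = 970 M⁻¹ min⁻¹, Ea = 60.0 kJ mol⁻¹, ΔH = −43.0 kJ mol⁻¹)
    E + L → J (k = 9.40 M⁻¹ min⁻¹, Ea = 56.0 kJ mol⁻¹)
    (constants at 110 °C)

In Thursday's flask the step from E + G to G + Z had done half of its turnover up to 5.0 h by 0.140 min, and the step from E + L to J had 100% of its turnover up to 5.0 h behind it at 1.00 h. In Thursday's at 2.50 h L stood at 0% of its charge and E at 43.4%, and pool times left fraction gives 43.4% against the 43.4% of E at the end. A further flask like Thursday's, with 0.25 M of E and L still at 0.0300 M, has a pool of 88.0%, so the same left fraction gives 54.6%, and that flask ends with 54.5% of E.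

The runs stem from a simulated flask from invented constants; noise was put on by code.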